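Remark on numbering and one assumption: ring atoms carry the numbers of the target skeleton (ring A = C1–C5 and C10, ring B = C5–C10, C11 = isopropylidene carbon; C3 ester oxygen, C4 and C5 methyls, C8 ketone, C9 hydroxyl), β is the face of the C5 methyl, and the decalin names below use this numbering. (S)-Pent-1-yn-3-ol is assumed to be available as a single enantiomer.

## Analysis of the target

The target is a trans-fused decalin of the eremophilane type whose C3 oxygen is esterified with (S,Z)-4-[(Z)-hex-2-enoyloxy]hex-2-enoic acid. Ring A carries the ester oxygen at C3 (α, equatorial), a secondary methyl at C4 (β, equatorial) and the quaternary methyl at C5 (β, axial). Ring B carries a plain methylene at C6, the isopropylidene at C7, the ketone at C8 and an equatorial (α) hydroxyl at C9, with H-10 α. The five ring stereocentres (3R,4R,5R,9S,10R) form one contiguous chain C3–C4–C5–C10–C9, with the two methyls cis and the C3 oxygen trans to them; the sixth centre (S) lies in the side chain. Sensitive groups are the C8/C9 α-ketol (enediol tautomerism, air oxidation), the cross-conjugated isopropylidene enone, the two Z-enoates (Z to E isomerisation, conjugate addition) and the allylic acyloxy centre. The hard part is the quaternary C5 next to the tertiary C4, both methyl-bearing, in one absolute configuration, together with three differentiated oxygens at C3, C8 and C9. Of the ring centres only C5 cannot be adjusted afterwards: C4 is α to a C3 carbonyl, C10 α to a C9 carbonyl, C9 α to the C8 ketone, and C3 is a carbinol open to reagent control. The strategy rests on the match of ring B, C5(CH3)–C6–C7–C8(O)–C9(O)–C10, with 2-methoxy-5-methyl-1,4-benzoquinone, and of C1–C4 (oxygen at C3, methyl at C4) with a 3-silyloxypenta-1,3-diene, so that one cycloaddition across C5=C10 closes ring A and creates C5.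

## Retrosynthetic reasoning

26 to 25: the two Z-alkenes are traced back to triple bonds. Alkynes cannot lose configuration during esterification and deprotection, so the labile Z,Z-diester exists only in the last flask. The forward step must add one equivalent of hydrogen per alkyne, cis, and leave the tetrasubstituted enone alone.

25 to 24, then 24 to 16 plus 23: the C3–O ester bond is cut, with inversion at C3. The C3 ketone is reduced most reliably to the axial 3β-alcohol 16, because the axial C5 methyl blocks the axial hydride path; the equatorial ester of the target then follows from an invertive esterification. The cut is convergent and brings the whole side chain, stereocentre included, as acid 23. The C9 hydroxyl stays silylated (24) so that only one hydroxyl meets the coupling.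

23 to 22, then 22 to 20 plus 21, 20 to 19 to 17: in the side chain the acyl–oxygen bond to the hexynoyl unit and the bond between the alkyne terminus and the carboxyl carbon are cut. The stereocentre is bought with 17. The carboxyl group is introduced first and masked as a tert-butyl ester, so that no strong base ever meets the ynoate ester.

16 to 15: the C3–H bond is cut, i.e. a late ketone reduction. Keeping C3 as a ketone up to 15 leaves C4 epimerisable for as long as possible and gives a ketone that a bulky hydride can tell apart from the shielded C8 enone.

15 to 13 (through 14), then 13 to 10 plus 11 (through 12): the C7=C11 double bond is traced to an aldol, which cuts the C7–C11 bond between a C7 enolate and 11. The C8 ketone has two α-positions, C7 and C9. Generating the enolate by conjugate reduction of the C6=C7 enone of 10 fixes the site without relying on selective deprotonation, and at the same time turns C6 into the methylene of the target.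

10 to 9 to 8: a silyl group is removed from the C9 oxygen and the configurations at C9 and C4 are traced back to their epimers. Both centres are α to a carbonyl in 8, so the forward step is an equilibration that puts the hydroxyl and the methyl equatorial.

8 to 6 (through 7): the C8 ketone with the C6=C7 double bond is the transposed form of the C6 carbonyl with the C8 methoxy enol ether; the C9 hydroxyl comes from the C9 ketone and the C3 ketone from the silyl enol ether. Carrying C3 as the enol ether through the hydride step keeps it out of the reduction and differentiates it from the ring B oxygens.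

6 to 5: only the configuration at C10 changes. The trans ring fusion is reached by enolisation of the C9 ketone, which is possible only while C9 is still a carbonyl, hence directly after the cycloaddition.

5 to 2 plus 4: the C4–C5 and C1–C10 bonds are cut, which opens ring A in a retro-[4+2] sense. This is the only place where a single step delivers ring A, the quaternary C5 and the full oxygen pattern of ring B from two achiral partners. The forward reaction has to fix the absolute configuration of C5 and the orientation of the two partners.

2 to 1 and 4 to 3: the quinone comes from the phenol by oxidation at the free para position, the diene from the enone by O-silylation of its enol; one step each.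

## Alternatives that were turned down

Alternative 1: ring A is taken from the enantiopure enone A1, and the C4–CH3 and C5–C6 bonds are made in one three-component operation. A methyl cuprate would add to C4 anti to the silyloxy group, and the resulting enolate would be alkylated at C5 with A2 to give A3. In its favour, the C3 oxygen is in place from the start, and the C4 and C5 methyls come out cis directly, relayed from C3. On that point it is stronger than the chosen route, which needs an epimerisation at C4 and an inversion at C3. Against it, the alkylation has to build a quaternary centre next to a fresh tertiary one from a cuprate-derived enolate, a slow step that competes with proton transfer and O-alkylation. The step closes no ring, and C6–C9 arrive as an unfunctionalised butynyl chain, so ring B, C10, both ring B oxygens and the isopropylidene are all still to be made. The chosen cycloaddition offers in exchange ring A, C5 and the complete C6/C8/C9 oxygen pattern in one catalytic step from achiral materials.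

Alternative 2: the C4–C5 bond is cut and ring B is seen as an arene. The phenolate of A4 would attack the methyl-bearing epoxide carbon through its para carbon, closing ring A and giving the dienone A5. In its favour, the epoxide transfers its configuration to C3 and C4, so the equatorial C3 hydroxyl and the cis methyls arise directly. Here it is stronger than the chosen route on C3 and C4. Against it, the ring must close in the six-membered endo sense at the more hindered epoxide carbon, while the five-membered exo closure to a spirocycle is the easier path. The para carbon is itself methyl-substituted, and the facial relation of C5 to C4 depends on the folding of a flexible tether. After the key step the tetrasubstituted C9=C10 enol ether and the C6=C7 bond have to be reduced with control of C10 and C9, centres that can then no longer be corrected by enolisation. The chosen route sets C10 and C9 under thermodynamic control and keeps its risk in a cycloaddition of a well-behaved class.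

Alternative 3: the C8–C9 bond is cut. An N-heterocyclic carbene would join the enal carbon of dialdehyde A6 to its C9 aldehyde and close ring B as the ketol A7. In its favour, A7 already holds the isopropylidene enone and the C9 hydroxyl, so very little remains after the key step; on endgame economy it is the strongest of the four. Against it, A6 contains C3, C4, C5 and C10 in final form, so the difficult stereochemistry is merely moved into a long synthesis of the substrate. The crossed acyloin has to start at the hindered, fully substituted enal rather than at the more accessible saturated aldehyde, which would give the wrong ketol. C10 is α to an aldehyde under basic conditions, and C9 is set without an obvious controlling element. The chosen route spends more steps after its key step, but the key step creates the ring system and the one centre that cannot be adjusted later.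

Key step: step 3

## Route

Step 1
Reactants: 1 2-methoxy-5-methylphenol
Product: 2 2-methoxy-5-methyl-1,4-benzoquinone
Conditions: K2NO(SO3)2 (2.2 equiv), KH2PO4 buffer, H2O/MeOH, 0 °C to rt
Reagents that add atoms: dipotassium nitrosodisulfonate, [K+].[K+].[O]N(S(=O)(=O)[O-])S(=O)(=O)[O-]
Why: Teuber oxidation: the nitroxyl radical abstracts the phenolic hydrogen and a second equivalent couples at the free para carbon; loss of imidodisulfonate leaves the para-quinone, with the methoxy and methyl groups in the 2,5-relationship needed for ring B.

Step 2
Reactants: 3 pent-1-en-3-one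
Product: 4 (Z)-tert-butyldimethyl(penta-1,3-dien-3-yloxy)silane
Conditions: TBSOTf (1.1 equiv), Et3N (1.5 equiv), Et2O, 0 °C
Reagents that add atoms: tert-butyldimethylsilyl trifluoromethanesulfonate, CC(C)(C)[Si](C)(C)OS(=O)(=O)C(F)(F)F
Why: Soft enolisation of the only enolisable α-position (the ethyl CH2) with silyl triflate and amine gives the silyl dienol ether; ethyl ketones give mainly the Z isomer (methyl cis to oxygen) under these conditions, which is the isomer that can react in the s-cis form.

Step 3
Reactants: 2 2-methoxy-5-methyl-1,4-benzoquinone; 4 (Z)-tert-butyldimethyl(penta-1,3-dien-3-yloxy)silane (1.5 equiv)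
Product: 5 cis-fused 3-(tert-butyldimethylsilyloxy)-8-methoxy-4α,5β-dimethyl-10βH-decala-2,7-diene-6,9-dione
Conditions: (S)-3,3-diphenyl-1-(o-tolyl)tetrahydro-1H,3H-pyrrolo[1,2-c][1,3,2]oxazaborole (22 mol %), HNTf2 (20 mol %), CH2Cl2, −78 °C
Reagents that add atoms: none
Why: The boron of the N-protonated oxazaborolidine binds the C9 carbonyl oxygen of 2 at the lone pair on the C10–H side (the other lone pair faces the C8 methoxy group), supported by a C10–H···O contact to the ring oxygen, and 4 adds in a concerted, asynchronous endo [4+2] in which the silyl enol ether terminus C4 bonds first to C5, the β-carbon of the activated enone, and C1 then bonds to C10. The closest known reaction type is the oxazaborolidinium-catalysed enantioselective Diels–Alder reaction of 2,5-disubstituted 1,4-benzoquinones with 2-silyloxy-1,3-dienes. Ring A is closed by this intermolecular cycloaddition, suprafacial on both partners, as a six-membered ring that contains the new C4–C5 and C1–C10 bonds. C5 is controlled by the catalyst: the C5=C10 bond lies over the phenyl group cis to the bound quinone, so the diene reaches only the open face, which for the (S)-catalyst should be the face that leaves the C5 methyl β. C10 follows from the suprafacial addition (H cis to the C5 methyl) and C4 from the endo approach of the Z-diene (methyl trans to the C5 methyl); both are provisional and are corrected in steps 4, 6 and 9. Site selectivity is secured by the methoxy group, which deactivates C7=C8. Regioselectivity is secured because C6=O is a vinylogous ester, so only the C9 carbonyl polarises C5=C10, while the silyloxy group makes C4 the nucleophilic diene terminus; face selectivity rests on the catalyst alone. The minor E-diene reaches the s-cis form with difficulty and should stay behind, and the slight excess of oxazaborolidine over HNTf2 avoids free acid that would cleave the silyl dienol ether.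

Step 4
Reactants: 5 cis-fused adduct
Product: 6 trans-fused 3-(tert-butyldimethylsilyloxy)-8-methoxy-4α,5β-dimethyl-10αH-decala-2,7-diene-6,9-dione
Conditions: DBU (0.2 equiv), PhMe, rt
Reagents that add atoms: none
Why: Reversible deprotonation at C10 gives a cross-conjugated dienolate of the ene-dione, and reprotonation should settle on the trans-fused isomer, in which the axial C5 methyl has a single syn-axial hydrogen because C3, C7 and C9 are trigonal; this is the usual base-mediated cis to trans isomerisation of quinone–diene adducts. C5 is quaternary and cannot change, and the silyl enol ether is inert to the amidine.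

Step 5
Reactants: 6 trans-fused adduct
Product: 8 9β-hydroxy-4α,5β-dimethyl-10αH-decal-6-ene-3,8-dione, via enol ether diol 7 (not isolated)
Conditions: LiAlH4, THF, −78 to 0 °C; then 1 M HCl, THF, rt
Reagents that add atoms: water, O
Why: Hydride adds 1,2 to the C9 ketone and to the vinylogous ester carbonyl C6 (silyl enol ethers survive). In acid the C6 allylic alcohol ionises with help of the C8 methoxy group, water adds at C8 and methanol is lost, which transposes the carbonyl to C8 with the C6=C7 double bond; the same acid hydrolyses the silyl enol ether to the C3 ketone. The C9 hydroxyl is expected β (hydride anti to the 1,3-related C5 methyl), but either epimer serves because step 6 resets it.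

Step 6
Reactants: 8 9β-hydroxy-4α,5β-dimethyl-10αH-decal-6-ene-3,8-dione
Product: 9 9α-hydroxy-4β,5β-dimethyl-10αH-decal-6-ene-3,8-dione
Conditions: NaOMe (0.3 equiv), degassed MeOH, 0 °C to rt, Ar
Reagents that add atoms: none
Why: Base-mediated epimerisation: C9 equilibrates through the enediolate of the α-ketol to the equatorial 9α-hydroxyl, since the 9β-hydroxyl is syn-axial to the C5 methyl, and the conjugated C8 enone is the stable ketol tautomer. C4 equilibrates through the C3 enolate toward the equatorial 4β-methyl, which is also the product of axial protonation anti to the C5 methyl.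

Step 7
Reactants: 9 9α-hydroxy-4β,5β-dimethyl-10αH-decal-6-ene-3,8-dione
Product: 10 9α-(tert-butyldimethylsilyloxy)-4β,5β-dimethyl-10αH-decal-6-ene-3,8-dione
Conditions: TBSOTf (1.2 equiv), 2,6-lutidine, CH2Cl2, −78 to −20 °C
Reagents that add atoms: tert-butyldimethylsilyl trifluoromethanesulfonate, CC(C)(C)[Si](C)(C)OS(=O)(=O)C(F)(F)F
Why: O-Silylation of the equatorial secondary hydroxyl; with the hindered pyridine base at low temperature the ketones are not converted into enol ethers. The silyl ether keeps the ketol out of the enolate, sulfonylation and coupling chemistry that follows.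

Step 8
Reactants: 10 9α-(tert-butyldimethylsilyloxy)-4β,5β-dimethyl-10αH-decal-6-ene-3,8-dione; 11 acetone
Product: 13 9α-(tert-butyldimethylsilyloxy)-7α-(2-hydroxypropan-2-yl)-4β,5β-dimethyl-10αH-decalin-3,8-dione, via dimethylphenylsilyl enol ether 12 (not isolated)
Conditions: [(Ph3P)CuH]6 (5 mol %), PhMe2SiH (1.05 equiv), PhMe, rt; then 11 (5 equiv), TiCl4 (1.2 equiv), CH2Cl2, −78 °C
Reagents that add atoms: none
Why: Copper hydride adds 1,4 to the enone much faster than 1,2 to the hindered saturated C3 ketone, and the copper enolate is silylated by the silane, which is kept limiting; the C7=C8 silyl enol ether therefore forms regiospecifically. A Mukaiyama aldol addition to 11 under TiCl4 then makes the C7–C11 bond; the configuration at C7 is of no consequence because it is lost in step 9.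

Step 9
Reactants: 13 aldol
Product: 15 9α-(tert-butyldimethylsilyloxy)-4β,5β-dimethyl-7-(propan-2-ylidene)-10αH-decalin-3,8-dione, via tertiary mesylate 14 (not isolated)
Conditions: MsCl (2 equiv), Et3N (4 equiv), CH2Cl2, 0 °C; then DBU (3 equiv), rt
Reagents that add atoms: none
Why: Sulfonylation of the tertiary alcohol through sulfene and E1cB elimination through the C7 enolate give the enone; DBU moves any isopropenyl isomer into conjugation. The same base keeps C4 and C9 under thermodynamic control, now with C6 saturated, where the 4β-methyl and the 9α-silyloxy group are both equatorial.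

Step 10
Reactants: 15 isopropylidene dione
Product: 16 9α-(tert-butyldimethylsilyloxy)-3β-hydroxy-4β,5β-dimethyl-7-(propan-2-ylidene)-10αH-decalin-8-one
Conditions: LiBH(s-Bu)3 (1.1 equiv), THF, −78 °C; aq. NH4Cl
Reagents that add atoms: none
Why: The bulky hydride attacks the C3 ketone along the equatorial path from the α face, because the axial path is blocked by the syn-axial C5 methyl, and should give the axial 3β-alcohol. The C8 carbonyl, flanked by the silyloxy-bearing C9 and the tetrasubstituted alkene, is shielded against both 1,2- and 1,4-addition.

Step 11
Reactants: 17 (S)-pent-1-yn-3-ol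
Product: 19 (S)-4-hydroxyhex-2-ynoic acid, via dilithium alkynide alkoxide 18 (not isolated)
Conditions: n-BuLi (2.1 equiv), THF, −78 to −30 °C; CO2, −78 °C to rt; aq. HCl
Reagents that add atoms: carbon dioxide, O=C=O
Why: Double deprotonation and C-carboxylation of the alkynide; the carbonate formed at the alkoxide reverts on acidification. The carbinol centre is not involved.

Step 12
Reactants: 19 (S)-4-hydroxyhex-2-ynoic acid
Product: 20 tert-butyl (S)-4-hydroxyhex-2-ynoate
Conditions: tert-butyl N,N'-diisopropylcarbamimidate (2 equiv), CH2Cl2, rt
Reagents that add atoms: tert-butyl N,N'-diisopropylcarbamimidate, CC(C)N=C(NC(C)C)OC(C)(C)C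
Why: The acidic ynoic acid protonates the isourea and is tert-butylated within the ion pair; the alcohol is not acidic enough to react, so the carboxyl group is masked selectively.

Step 13
Reactants: 20 tert-butyl (S)-4-hydroxyhex-2-ynoate; 21 hex-2-ynoic acid
Product: 22 tert-butyl (S)-4-(hex-2-ynoyloxy)hex-2-ynoate
Conditions: DCC (1.2 equiv), DMAP (5 mol %), CH2Cl2, 0 °C
Reagents that add atoms: none
Why: Steglich esterification of the secondary propargylic alcohol; low temperature and little DMAP limit conjugate addition to the ynoate and isomerisation to the allenoate. The C–O bond of the carbinol is untouched, so the configuration is retained.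

Step 14
Reactants: 22 tert-butyl (S)-4-(hex-2-ynoyloxy)hex-2-ynoate
Product: 23 (S)-4-(hex-2-ynoyloxy)hex-2-ynoic acid
Conditions: CF3CO2H/CH2Cl2 (1:4), 0 °C to rt
Reagents that add atoms: none
Why: Acidolysis of the tert-butyl ester through the tert-butyl cation; the ynoate ester and the propargylic acyloxy group, which sits on an electron-poor alkyne, do not ionise under these conditions.

Step 15
Reactants: 16 3β-alcohol; 23 (S)-4-(hex-2-ynoyloxy)hex-2-ynoic acid
Product: 24 9α-(tert-butyldimethylsilyloxy)-4β,5β-dimethyl-8-oxo-7-(propan-2-ylidene)-10αH-decalin-3α-yl (S)-4-(hex-2-ynoyloxy)hex-2-ynoate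
Conditions: PPh3 (2 equiv), DIAD (2 equiv), PhMe, 0 °C (betaine formed first), then 23, then 16, 0 °C to rt
Reagents that add atoms: none
Why: Mitsunobu esterification: the axial 3β-oxyphosphonium is displaced from the α face by the carboxylate of the strongly acidic ynoic acid, with inversion to the equatorial 3α-ester. Forming the betaine first keeps free phosphine away from the ynoate units.

Step 16
Reactants: 24 silyl ether
Product: 25 9α-hydroxy-4β,5β-dimethyl-8-oxo-7-(propan-2-ylidene)-10αH-decalin-3α-yl (S)-4-(hex-2-ynoyloxy)hex-2-ynoate
Conditions: HF·pyridine, THF, 0 °C to rt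
Reagents that add atoms: none
Why: Fluoride-driven cleavage of the secondary silyl ether under buffered acidic conditions, which leave the esters, the ynoates and the equatorial α-ketol untouched.

Step 17
Reactants: 25 diyne
Product: 26 (3R,4R,5R,9S,10R)-9-hydroxy-4,5-dimethyl-8-oxo-7-(propan-2-ylidene)decalin-3-yl (S,Z)-4-[(Z)-hex-2-enoyloxy]hex-2-enoate
Conditions: H2 (1 atm), Pd/CaCO3–Pb(OAc)2, quinoline, EtOAc, rt, stopped after 2 equiv H2
Reagents that add atoms: none
Why: Syn addition of hydrogen to each alkyne on the poisoned palladium surface gives both Z-enoates; the tetrasubstituted enone, the ketone and the allylic C–O bonds are not reduced by this catalyst.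

## Compound list

1 | 2-methoxy-5-methylphenol | COc1ccc(C)cc1O | starting material
2 | 2-methoxy-5-methyl-1,4-benzoquinone | COC1=CC(=O)C(C)=CC1=O | intermediate
3 | pent-1-en-3-one | CCC(=O)C=C | starting material
4 | (Z)-tert-butyldimethyl(penta-1,3-dien-3-yloxy)silane | C=C/C(O[Si](C)(C)C(C)(C)C)=C/C | intermediate
5 | cis-fused 3-(tert-butyldimethylsilyloxy)-8-methoxy-4α,5β-dimethyl-10βH-decala-2,7-diene-6,9-dione | CC(C)(C)[Si](C)(C)OC1=CC[C@@H]2C(=O)C(OC)=CC(=O)[C@]2(C)[C@@H]1C | intermediate
6 | trans-fused 3-(tert-butyldimethylsilyloxy)-8-methoxy-4α,5β-dimethyl-10αH-decala-2,7-diene-6,9-dione | CC(C)(C)[Si](C)(C)OC1=CC[C@H]2C(=O)C(OC)=CC(=O)[C@]2(C)[C@@H]1C | intermediate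
7 | 3-(tert-butyldimethylsilyloxy)-8-methoxy-4α,5β-dimethyl-10αH-decala-2,7-diene-6β,9β-diol | CC(C)(C)[Si](C)(C)OC1=CC[C@H]2[C@@H](O)C(OC)=C[C@@H](O)[C@]2(C)[C@@H]1C | intermediate (not isolated)
8 | 9β-hydroxy-4α,5β-dimethyl-10αH-decal-6-ene-3,8-dione | O=C1CC[C@H]2[C@@H](O)C(=O)C=C[C@]2(C)[C@@H]1C | intermediate
9 | 9α-hydroxy-4β,5β-dimethyl-10αH-decal-6-ene-3,8-dione | O=C1CC[C@H]2[C@H](O)C(=O)C=C[C@]2(C)[C@H]1C | intermediate
10 | 9α-(tert-butyldimethylsilyloxy)-4β,5β-dimethyl-10αH-decal-6-ene-3,8-dione | O=C1CC[C@H]2[C@H](O[Si](C)(C)C(C)(C)C)C(=O)C=C[C@]2(C)[C@H]1C | intermediate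
11 | acetone | CC(C)=O | starting material
12 | 9α-(tert-butyldimethylsilyloxy)-8-(dimethylphenylsilyloxy)-4β,5β-dimethyl-10αH-decal-7-en-3-one | O=C1CC[C@H]2[C@H](O[Si](C)(C)C(C)(C)C)C(O[Si](C)(C)c3ccccc3)=CC[C@]2(C)[C@H]1C | intermediate (not isolated)
13 | 9α-(tert-butyldimethylsilyloxy)-7α-(2-hydroxypropan-2-yl)-4β,5β-dimethyl-10αH-decalin-3,8-dione | O=C1CC[C@H]2[C@H](O[Si](C)(C)C(C)(C)C)C(=O)[C@H](C(C)(C)O)C[C@]2(C)[C@H]1C | intermediate
14 | methanesulfonate of 13 at the tertiary hydroxyl | O=C1CC[C@H]2[C@H](O[Si](C)(C)C(C)(C)C)C(=O)[C@H](C(C)(C)OS(C)(=O)=O)C[C@]2(C)[C@H]1C | intermediate (not isolated)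
15 | 9α-(tert-butyldimethylsilyloxy)-4β,5β-dimethyl-7-(propan-2-ylidene)-10αH-decalin-3,8-dione | O=C1CC[C@H]2[C@H](O[Si](C)(C)C(C)(C)C)C(=O)C(=C(C)C)C[C@]2(C)[C@H]1C | intermediate
16 | 9α-(tert-butyldimethylsilyloxy)-3β-hydroxy-4β,5β-dimethyl-7-(propan-2-ylidene)-10αH-decalin-8-one | O[C@H]1CC[C@H]2[C@H](O[Si](C)(C)C(C)(C)C)C(=O)C(=C(C)C)C[C@]2(C)[C@H]1C | intermediate
17 | (S)-pent-1-yn-3-ol | C#C[C@@H](O)CC | starting material
18 | dilithium salt of 17 (alkynide and alkoxide) | [Li+].[Li+].[C-]#C[C@@H]([O-])CC | intermediate (not isolated)
19 | (S)-4-hydroxyhex-2-ynoic acid | OC(=O)C#C[C@@H](O)CC | intermediate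
20 | tert-butyl (S)-4-hydroxyhex-2-ynoate | CC(C)(C)OC(=O)C#C[C@@H](O)CC | intermediate
21 | hex-2-ynoic acid | CCCC#CC(=O)O | starting material
22 | tert-butyl (S)-4-(hex-2-ynoyloxy)hex-2-ynoate | CCCC#CC(=O)O[C@H](C#CC(=O)OC(C)(C)C)CC | intermediate
23 | (S)-4-(hex-2-ynoyloxy)hex-2-ynoic acid | CCCC#CC(=O)O[C@H](C#CC(=O)O)CC | intermediate
24 | 9α-(tert-butyldimethylsilyloxy)-4β,5β-dimethyl-8-oxo-7-(propan-2-ylidene)-10αH-decalin-3α-yl (S)-4-(hex-2-ynoyloxy)hex-2-ynoate | CCCC#CC(=O)O[C@H](C#CC(=O)O[C@@H]1CC[C@H]2[C@H](O[Si](C)(C)C(C)(C)C)C(=O)C(=C(C)C)C[C@]2(C)[C@H]1C)CC | intermediate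
25 | 9α-hydroxy-4β,5β-dimethyl-8-oxo-7-(propan-2-ylidene)-10αH-decalin-3α-yl (S)-4-(hex-2-ynoyloxy)hex-2-ynoate | CCCC#CC(=O)O[C@H](C#CC(=O)O[C@@H]1CC[C@H]2[C@H](O)C(=O)C(=C(C)C)C[C@]2(C)[C@H]1C)CC | intermediate
26 | (3R,4R,5R,9S,10R)-9-hydroxy-4,5-dimethyl-8-oxo-7-(propan-2-ylidene)decalin-3-yl (S,Z)-4-[(Z)-hex-2-enoyloxy]hex-2-enoate | CCC/C=C\C(=O)O[C@H](/C=C\C(=O)O[C@@H]1CC[C@H]2[C@H](O)C(=O)C(=C(C)C)C[C@]2(C)[C@H]1C)CC | target

## Step count and least certain steps

Total: 17 steps. Longest linear sequence: 12 steps (1, 3, 4, 5, 6, 7, 8, 9, 10, 15, 16, 17; from 1 to 26).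

Step 3 (key step). The most likely failure is binding of the catalyst at the more basic C6 carbonyl oxygen (the vinylogous ester) instead of C9. That would either sequester the catalyst or polarise C5=C10 the other way, so that C4 bonds to C10 and face control is poor. Protodesilylation of 4 by traces of free acid is the second concern. Should only the sense of induction be opposite, the enantiomeric catalyst is taken. Fallback: 2 and 4 are combined without catalyst in toluene at 80 °C, where the free quinone reacts under control of its C9 carbonyl, to give the racemic cis adduct F1. DBU as in step 4 gives the racemic trans adduct F2, and preparative chromatography of F2 on a chiral stationary phase returns to the route at 6.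

Step 6 (with the base treatment of step 9). The equatorial preference at C4 is only moderate, because the 4β-methyl is gauche to the C5 methyl, so equilibration may stop at a mixture; the free ketol may also suffer air oxidation through its enediolate. Fallback for C4, setting out from 15 that still contains its C4 epimer F3: TMSOTf and Et3N convert the C3 ketone of both epimers into the more substituted C3=C4 trimethylsilyl enol ether F4, which no longer has a centre at C4. Protonation of F4 with dilute HCl in THF at 0 °C delivers hydrogen to C4 along the axial path on the α face, anti to the C5 methyl, and comes back to the route at 15. Any less substituted enol ether simply returns unchanged ketone.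

Step 8. The risks are competing hydrosilylation of the C3 ketone and slow addition of the hindered silyl enol ether to a ketone acceptor, which would end in simple protonation. Fallback, setting out from 10: LiBH(s-Bu)3 (2.2 equiv) reduces the C3 ketone 1,2 and the enone 1,4 in one operation to the dilithium enolate alkoxide F5. After addition of ZnCl2, F5 is intercepted by 11 to give the 3β-hydroxy aldol F6. Acid-catalysed dehydration (p-TsOH, PhH, 50 °C), to which the isolated secondary alcohol is inert, joins the route at 16 and makes step 10 unnecessary.

Step 15. The axial alcohol is flanked by the C4 methyl and is syn-axial to the C5 methyl, so slow activation followed by elimination toward C2 or C4 can compete with substitution, and residual phosphine can add to the ynoate units of the valuable acid. Fallback, setting out from 16: Mitsunobu inversion with 4-nitrobenzoic acid gives the 3α 4-nitrobenzoate F7. Methanolysis (K2CO3, MeOH) gives the 3α-alcohol F8, which is acylated with 23 (DCC, cat. DMAP) with retention and comes back to the route at 24.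

Step 17. Two conjugated alkynes must each take up exactly one equivalent of hydrogen; over-reduction to the saturated esters or Z to E isomerisation on the catalyst would give inseparable by-products at the last stage. Fallback, setting out from 22: semihydrogenation over Pd/CaCO3–Pb(OAc)2 at the stage of the small diester, where purification is easy, gives the (Z,Z)-diester F9, and acidolysis gives the (Z,Z)-acid F10. Mitsunobu coupling of F10 with 16 gives the 9-O-silyl ether F11 of the target, and HF·pyridine returns to the route at 26.

## Further compounds

F1 | step 3 | racemic cis adduct (5 together with its enantiomer) | CC(C)(C)[Si](C)(C)OC1=CC[C@@H]2C(=O)C(OC)=CC(=O)[C@]2(C)[C@@H]1C.CC(C)(C)[Si](C)(C)OC1=CC[C@H]2C(=O)C(OC)=CC(=O)[C@@]2(C)[C@H]1C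
F2 | step 3 | racemic trans adduct (6 together with its enantiomer) | CC(C)(C)[Si](C)(C)OC1=CC[C@H]2C(=O)C(OC)=CC(=O)[C@]2(C)[C@@H]1C.CC(C)(C)[Si](C)(C)OC1=CC[C@@H]2C(=O)C(OC)=CC(=O)[C@@]2(C)[C@H]1C
F3 | step 6 | C4 epimer of 15 (4α-methyl) | O=C1CC[C@H]2[C@H](O[Si](C)(C)C(C)(C)C)C(=O)C(=C(C)C)C[C@]2(C)[C@@H]1C
F4 | step 6 | C3=C4 trimethylsilyl enol ether of 15 | C[Si](C)(C)OC=1CC[C@H]2[C@H](O[Si](C)(C)C(C)(C)C)C(=O)C(=C(C)C)C[C@]2(C)C=1C
F5 | step 8 | dilithium C7=C8 enolate 3β-alkoxide from 10 | [Li+].[Li+].[O-][C@H]1CC[C@H]2[C@H](O[Si](C)(C)C(C)(C)C)C([O-])=CC[C@]2(C)[C@H]1C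
F6 | step 8 | 9α-(tert-butyldimethylsilyloxy)-3β-hydroxy-7α-(2-hydroxypropan-2-yl)-4β,5β-dimethyl-10αH-decalin-8-one | O[C@H]1CC[C@H]2[C@H](O[Si](C)(C)C(C)(C)C)C(=O)[C@H](C(C)(C)O)C[C@]2(C)[C@H]1C
F7 | step 15 | 3α 4-nitrobenzoate of the C3 epimer of 16 | O=C(O[C@@H]1CC[C@H]2[C@H](O[Si](C)(C)C(C)(C)C)C(=O)C(=C(C)C)C[C@]2(C)[C@H]1C)c1ccc(cc1)[N+](=O)[O-]
F8 | step 15 | 9α-(tert-butyldimethylsilyloxy)-3α-hydroxy-4β,5β-dimethyl-7-(propan-2-ylidene)-10αH-decalin-8-one | O[C@@H]1CC[C@H]2[C@H](O[Si](C)(C)C(C)(C)C)C(=O)C(=C(C)C)C[C@]2(C)[C@H]1C
F9 | step 17 | tert-butyl (S,Z)-4-[(Z)-hex-2-enoyloxy]hex-2-enoate | CCC/C=C\C(=O)O[C@H](/C=C\C(=O)OC(C)(C)C)CC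
F10 | step 17 | (S,Z)-4-[(Z)-hex-2-enoyloxy]hex-2-enoic acid | CCC/C=C\C(=O)O[C@H](/C=C\C(=O)O)CC
F11 | step 17 | 9-O-tert-butyldimethylsilyl ether of 26 | CCC/C=C\C(=O)O[C@H](/C=C\C(=O)O[C@@H]1CC[C@H]2[C@H](O[Si](C)(C)C(C)(C)C)C(=O)C(=C(C)C)C[C@]2(C)[C@H]1C)CC
A1 | alternative 1 | (R)-4-(tert-butyldimethylsilyloxy)-2-methylcyclohex-2-en-1-one | CC(C)(C)[Si](C)(C)O[C@@H]1CCC(=O)C(C)=C1
A2 | alternative 1 | 1-bromobut-2-yne | CC#CCBr
A3 | alternative 1 | 2-(but-2-ynyl)-4-(tert-butyldimethylsilyloxy)-2,3-dimethylcyclohexanone with the C3, C4 and C5 configuration of the target | CC(C)(C)[Si](C)(C)O[C@@H]1CCC(=O)[C@](C)(CC#CC)[C@H]1C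
A4 | alternative 2 | 2-(methoxymethoxy)-4-methyl-3-{2-[(2R,3R)-3-methyloxiran-2-yl]ethyl}phenol | C[C@H]1O[C@@H]1CCc1c(C)ccc(O)c1OCOC
A5 | alternative 2 | bicyclic dienone with free C3 hydroxyl, cis C4 and C5 methyls, C8 ketone and C9 methoxymethyl enol ether | O[C@@H]1CCC2=C(OCOC)C(=O)C=C[C@]2(C)[C@H]1C
A6 | alternative 3 | seco-dialdehyde: ring A with C3 silyloxy, C4 and C5 methyls, C10 formyl (C9) and at C5 the 2-formyl-3-methylbut-2-enyl chain (C6–C8, C11) | CC(C)(C)[Si](C)(C)O[C@@H]1CC[C@@H](C=O)[C@](C)(CC(C=O)=C(C)C)[C@H]1C
A7 | alternative 3 | 3α-(tert-butyldimethylsilyloxy)-9α-hydroxy-4β,5β-dimethyl-7-(propan-2-ylidene)-10αH-decalin-8-one | CC(C)(C)[Si](C)(C)O[C@@H]1CC[C@H]2[C@H](O)C(=O)C(=C(C)C)C[C@]2(C)[C@H]1C
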